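**Plan**
1. Retrosynthesis: cut the two angelate C–O bonds and the 8,9-epoxide. Trace O10 and C8=C9 back to a C7=C8–C9=C10 dienone, and C4–OH/C5–H back to a C4=C5 enone. Both are conjugated to a C6 ketone, and this trienone is the oxidised form of a 6-methoxycycloheptatriene.
2. Key cut: bonds C1–C5 and C1–C10. Taking C1 out of the seven-membered ring leaves a benzene ring (C5–C10) on an open chain, (S)-2-diazo-5-aryl-6-methylheptan-3-one.
3. Enabling feature: quaternary C1 carries CH3, lies between C5 and C10 in the seven-membered ring, and sits next to oxygenated C2 in the five-membered ring, so it can be the carbene carbon of an α-diazo ketone. C8–CH3 is para and O6 ortho to C5, so the arene is a plain 3-methylanisole unit.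
4. Forward: a conjugate addition joins arene and chain, and diazoethane brings C1 with its CH3. One rhodium-carbene event then closes the cyclopentanone and expands the six-membered ring to the seven-membered ring. Only redox and C–O bond-forming steps follow, with the esters last.
5. Stereochemistry: the catalyst sets C4. C4 sets C1 (Buchner step) and C2 (hydride) and is then erased. The C1 methyl and 2β-OH re-set C4, and C5 follows by equilibration. The cis-fused fold sets C10, 4β-OH delivers hydride to C6, and 10α/6α-OH direct the epoxide.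

Key step: step 5

Numbering and faces: daucane numbering is used (C1 quaternary ring-fusion carbon, C2–C4 rest of the five-membered ring, C5 ring-fusion CH, C6–C10 rest of the seven-membered ring); α is the face that carries the C1 methyl group and β is the other face.
Assumption: the sense of induction in step 1 is taken from the behaviour of (E)-β-alkyl enones and enoates toward rhodium/BINAP catalysts; if it proves opposite, the ligand antipode is used.

Step 1
Reactants: 1 (2-methoxy-4-methylphenyl)boronic acid; 2 ethyl (E)-4-methylpent-2-enoate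
Product: 3 ethyl (S)-3-(2-methoxy-4-methylphenyl)-4-methylpentanoate
Conditions: [Rh(OH)((S)-BINAP)]2 (1.5 mol%), dioxane/H2O 10:1, 40 °C
Reagents that add atoms: none
Why: Hayashi–Miyaura asymmetric 1,4-addition, in which the BINAP-bound aryl–rhodium species inserts one enantiotopic face of the (E)-enoate and hydrolysis of the rhodium enolate frees 3, setting C4 as (S).

Step 2
Reactants: 3 ethyl (S)-3-(2-methoxy-4-methylphenyl)-4-methylpentanoate
Product: 4 (S)-3-(2-methoxy-4-methylphenyl)-4-methylpentanoic acid
Conditions: LiOH, THF/H2O, rt; then 1 M HCl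
Reagents that add atoms: lithium hydroxide [Li+].[OH-]
Why: Ester saponification by acyl–oxygen cleavage, which does not touch the β-stereocentre C4.

Step 3
Reactants: 5 N-ethyl-N-nitrosourea
Product: 6 diazoethane (dried ethereal solution)
Conditions: 40% aq KOH, Et2O, 0 °C; organic layer dried over KOH pellets
Reagents that add atoms: none
Why: Base-induced fragmentation of an N-alkyl-N-nitrosourea, the standard way to generate a diazoalkane.

Step 4
Reactants: 4 (S)-3-(2-methoxy-4-methylphenyl)-4-methylpentanoic acid; 6 diazoethane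
Product: 8 (S)-2-diazo-5-(2-methoxy-4-methylphenyl)-6-methylheptan-3-one, via acid chloride 7 (not isolated)
Conditions: (COCl)2, DMF (cat.), CH2Cl2, 0 °C to rt, evaporate; 6 (3 equiv), Et2O, −20 °C to rt
Reagents that add atoms: oxalyl chloride ClC(=O)C(=O)Cl (chlorine of 7 only)
Why: Acylation of a diazoalkane by an acid chloride (first stage of an Arndt–Eistert sequence) places the diazo carbon C1 with its methyl group regiospecifically next to C2, a second equivalent of 6 taking up the HCl.

Step 5
Reactants: 8 (S)-2-diazo-5-(2-methoxy-4-methylphenyl)-6-methylheptan-3-one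
Product: 10 (3S,8aR)-3-isopropyl-4-methoxy-6,8a-dimethyl-3,8a-dihydroazulen-1(2H)-one (6-methoxydauca-5,7,9-trien-2-one; 1α-CH3; 4β-isopropyl), via norcaradiene 9 (not isolated)
Conditions: Rh2(OAc)4 (0.5 mol%), CH2Cl2, reflux, slow addition of 8
Reagents that add atoms: none
Why: Rh2(OAc)4 expels N2 from 8 and the electrophilic rhodium carbene at C1 adds across the C5–C10 (ipso–ortho) π bond of the arene to give norcaradiene 9, whose C5–C10 σ bond opens at once by disrotatory 6π electrocyclic ring opening, so that C1 is inserted into the six-membered ring C5–C10 and turns it into the seven-membered ring (intramolecular Buchner reaction). The closest known reaction type is the Rh2(OAc)4-catalysed cyclisation of 2-diazo-5-arylalkan-3-ones to trans-3-alkyl-8a-methyl-3,8a-dihydroazulen-1(2H)-ones. The cyclopentanone closes by C1–C5 bond formation as part of a [2+1] cycloaddition in which the three-atom tether C2–C3–C4 lets the carbene reach only the ipso–ortho bond (five-membered, exo to the reacting π bond), the transient cyclopropane closes by C1–C10 bond formation, and the seven-membered ring is not closed but arises by cleavage of C5–C10. The one lasting new stereocentre, quaternary C1, is controlled by C4: allylic 1,3-strain holds C4–H in the arene plane beside the ortho OCH3, C3 and the isopropyl group then flank opposite faces, and the carbene attacks from the face of C3, which places the C1 methyl trans to the isopropyl group (C5 and C10 of 9 become sp2 again). The same conformer tilts C3 toward C10 and so secures regioselectivity for the unsubstituted C5–C10 bond over C5–C6(OCH3). Chemoselectivity is needed over 1,2-hydride shift from the C1 methyl group, 1,5 C–H insertion into the isopropyl methine and aromatic substitution to a 2-tetralone; the electron-rich arene held over the carbene, the carboxylate ligands, acid-free conditions and slow addition secure it.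

Step 6
Reactants: 10 6-methoxydauca-5,7,9-trien-2-one
Product: 11 6-methoxydauca-5,7,9-trien-2β-ol (1α-CH3; 4β-isopropyl)
Conditions: NaBH4, MeOH/THF, −20 °C
Reagents that add atoms: none
Why: Substrate-controlled borohydride 1,2-reduction, in which allylic 1,3-strain with the C6 methoxy group keeps the C4 isopropyl group pseudo-axial on the β face where, together with C10, it blocks the trajectory to C2, so hydride should enter from the α face and give the 2β-alcohol.

Step 7
Reactants: 11 6-methoxydauca-5,7,9-trien-2β-ol
Product: 12 2β-hydroxydauca-4,7,9-trien-6-one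
Conditions: DDQ (1.1 equiv), acetone/H2O 19:1, 0 °C
Reagents that add atoms: water O
Why: DDQ dehydrogenation of an enol ether, in which hydride abstraction from the tertiary allylic C4–H gives an oxocarbenium ion delocalised over C4–C10 and water at C6 expels methanol to leave the cross-conjugated trienone, the C4 stereocentre being given up on purpose after it has set C1 and C2.

Step 8
Reactants: 12 2β-hydroxydauca-4,7,9-trien-6-one
Product: 13 4β,5β-epoxy-2β-hydroxydauca-7,9-dien-6-one
Conditions: mCPBA (1.0 equiv), CH2Cl2, −10 °C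
Reagents that add atoms: mCPBA OOC(=O)c1cccc(Cl)c1
Why: Hydroxyl-directed Prilezhaev epoxidation, in which the peracid should pick the only tetrasubstituted alkene (as peracids do with the more substituted arm of cross-conjugated dienones; isopropyl/C6=O strain twists it out of conjugation), and the 2β-OH of the cyclopent-3-enol unit together with α-face shielding by the C1 methyl should send oxygen to the β face, setting C4.

Step 9
Reactants: 13 4β,5β-epoxy-2β-hydroxydauca-7,9-dien-6-one
Product: 15 2β,4β-dihydroxy-5αH-dauca-7,9-dien-6-one (cis-fused), via 5-epimer 14 (not isolated)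
Conditions: SmI2 (2.2 equiv), THF/MeOH, −78 °C; work-up; DBU (0.2 equiv), CH2Cl2, rt
Reagents that add atoms: none
Why: SmI2 reduction of an α,β-epoxy ketone cleaves only the C5–O bond, so O4 keeps its β configuration, and base equilibration of the enolisable C5 should favour the cis-fused aldol 15, the only epimer that places C6 anti to the isopropyl group and allows an O4–H···O=C6 hydrogen bond.

Step 10
Reactants: 15 2β,4β-dihydroxy-5αH-dauca-7,9-dien-6-one
Product: 16 4β-hydroxy-2β-(triethylsilyloxy)-5αH-dauca-7,9-dien-6-one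
Conditions: Et3SiCl, imidazole, DMF, 0 °C
Reagents that add atoms: chlorotriethylsilane CC[Si](Cl)(CC)CC
Why: Silyl ether formation selective for the secondary 2β-OH over the tertiary, hydrogen-bonded 4β-OH, which must stay free to direct step 13, while the silyl ether adds to the shielding of the β face.

Step 11
Reactants: 16 4β-hydroxy-2β-(triethylsilyloxy)-5αH-dauca-7,9-dien-6-one
Product: 17 9α,10α-epoxy-4β-hydroxy-2β-(triethylsilyloxy)-5αH-dauc-7-en-6-one
Conditions: mCPBA (1.2 equiv), CH2Cl2, 0 °C
Reagents that add atoms: mCPBA OOC(=O)c1cccc(Cl)c1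
Why: Prilezhaev epoxidation of the γ,δ-alkene of a linear dienone (the least deactivated alkene), with attack expected on the convex α face of the folded cis-hydroazulene because its concave β face is roofed by C2–OSiEt3 and C4–OH, which sets C10.

Step 12
Reactants: 17 9α,10α-epoxy-4β-hydroxy-2β-(triethylsilyloxy)-5αH-dauc-7-en-6-one
Product: 18 4β,10α-dihydroxy-2β-(triethylsilyloxy)-5αH-dauc-8-en-6-one
Conditions: SmI2 (2.2 equiv), THF/MeOH, −90 °C
Reagents that add atoms: none
Why: Vinylogous SmI2 reduction of a γ,δ-epoxy enone, in which electron transfer to the enone expels the allylic C9–O bond, kinetic α-protonation of the samarium dienolate at C7 leaves C8=C9 out of conjugation, and the untouched C10–O bond keeps the α configuration.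

Step 13
Reactants: 18 4β,10α-dihydroxy-2β-(triethylsilyloxy)-5αH-dauc-8-en-6-one
Product: 19 2β-(triethylsilyloxy)-5αH-dauc-8-ene-4β,6α,10α-triol
Conditions: Me4NBH(OAc)3, MeCN/AcOH 1:1, −30 °C
Reagents that add atoms: none
Why: Evans–Saksena reduction, in which exchange of an acetate for the 4β-OH ties the borohydride to the β face and intramolecular hydride delivery to C6 gives the 1,3-anti diol, that is the 6α-alcohol.

Step 14
Reactants: 19 2β-(triethylsilyloxy)-5αH-dauc-8-ene-4β,6α,10α-triol
Product: 20 8α,9α-epoxy-2β-(triethylsilyloxy)-5αH-daucane-4β,6α,10α-triol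
Conditions: VO(acac)2 (5 mol%), t-BuOOH, CH2Cl2, 0 °C
Reagents that add atoms: tert-butyl hydroperoxide CC(C)(C)OO
Why: Vanadium-catalysed hydroxyl-directed epoxidation, in which the allylic 10α-OH (backed by the homoallylic 6α-OH) binds the vanadium peroxide and delivers oxygen to the α face of C8=C9, giving the cis-epoxy alcohol and setting C8 and C9.

Step 15
Reactants: 20 8α,9α-epoxy-2β-(triethylsilyloxy)-5αH-daucane-4β,6α,10α-triol; 21 angelic acid ((Z)-2-methylbut-2-enoic acid)
Product: 23 6α,10α-bis(angeloyloxy)-8α,9α-epoxy-2β-(triethylsilyloxy)-5αH-daucan-4β-ol, via mixed anhydride 22 (not isolated)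
Conditions: 21, 2,4,6-Cl3C6H2COCl, Et3N, toluene, rt; then 20, 80 °C
Reagents that add atoms: angelic acid 21 C/C=C(/C)C(=O)O; 2,4,6-trichlorobenzoyl chloride O=C(Cl)c1c(Cl)cc(Cl)cc1Cl (aroyl part of 22 only)
Why: Yamaguchi-type esterification with the preformed mixed anhydride and no nucleophilic catalyst, the reaction type known to transfer the angeloyl group without Z to E isomerisation, in which the two secondary alcohols on the convex α face react and the tertiary 4β-OH does not.

Step 16
Reactants: 23 6α,10α-bis(angeloyloxy)-8α,9α-epoxy-2β-(triethylsilyloxy)-5αH-daucan-4β-ol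
Product: 24 6α,10α-bis(angeloyloxy)-8α,9α-epoxy-5αH-daucane-2β,4β-diol (CNP0265715.2)
Conditions: HF·pyridine, pyridine/THF, 0 °C
Reagents that add atoms: none
Why: Fluoride-driven cleavage of the Si–O bond under buffered conditions, which the esters, the trisubstituted epoxide and the tertiary alcohol tolerate.

**Compound list**
1 | (2-methoxy-4-methylphenyl)boronic acid | COc1cc(C)ccc1B(O)O | starting material
2 | ethyl (E)-4-methylpent-2-enoate | CCOC(=O)/C=C/C(C)C | starting material
3 | ethyl (S)-3-(2-methoxy-4-methylphenyl)-4-methylpentanoate | CCOC(=O)C[C@@H](C(C)C)c1ccc(C)cc1OC | intermediate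
4 | (S)-3-(2-methoxy-4-methylphenyl)-4-methylpentanoic acid | OC(=O)C[C@@H](C(C)C)c1ccc(C)cc1OC | intermediate
5 | N-ethyl-N-nitrosourea | CCN(N=O)C(N)=O | starting material
6 | diazoethane | CC=[N+]=[N-] | intermediate
7 | (S)-3-(2-methoxy-4-methylphenyl)-4-methylpentanoyl chloride | ClC(=O)C[C@@H](C(C)C)c1ccc(C)cc1OC | intermediate
8 | (S)-2-diazo-5-(2-methoxy-4-methylphenyl)-6-methylheptan-3-one | CC(=[N+]=[N-])C(=O)C[C@@H](C(C)C)c1ccc(C)cc1OC | intermediate
9 | norcaradiene valence tautomer of 10 (cyclopropane C1–C5–C10, diene C6=C7–C8=C9) | COC1=CC(C)=C[C@@H]3[C@@]2(C)C(=O)C[C@@H](C(C)C)[C@]123 | intermediate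
10 | (3S,8aR)-3-isopropyl-4-methoxy-6,8a-dimethyl-3,8a-dihydroazulen-1(2H)-one | COC1=C2[C@H](C(C)C)CC(=O)[C@]2(C)C=CC(C)=C1 | intermediate
11 | 6-methoxydauca-5,7,9-trien-2β-ol (1α-CH3, 4β-isopropyl) | COC1=C2[C@H](C(C)C)C[C@H](O)[C@]2(C)C=CC(C)=C1 | intermediate
12 | 2β-hydroxydauca-4,7,9-trien-6-one | O=C1C=C(C)C=C[C@@]2(C)[C@@H](O)CC(C(C)C)=C12 | intermediate
13 | 4β,5β-epoxy-2β-hydroxydauca-7,9-dien-6-one | O=C1C=C(C)C=C[C@@]2(C)[C@@H](O)C[C@@]3(C(C)C)O[C@@]123 | intermediate
14 | 2β,4β-dihydroxy-5βH-dauca-7,9-dien-6-one (trans-fused 5-epimer) | O=C1C=C(C)C=C[C@@]2(C)[C@@H](O)C[C@](O)(C(C)C)[C@H]12 | intermediate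
15 | 2β,4β-dihydroxy-5αH-dauca-7,9-dien-6-one (cis-fused) | O=C1C=C(C)C=C[C@@]2(C)[C@@H](O)C[C@](O)(C(C)C)[C@@H]12 | intermediate
16 | 4β-hydroxy-2β-(triethylsilyloxy)-5αH-dauca-7,9-dien-6-one | O=C1C=C(C)C=C[C@@]2(C)[C@@H](O[Si](CC)(CC)CC)C[C@](O)(C(C)C)[C@@H]12 | intermediate
17 | 9α,10α-epoxy-4β-hydroxy-2β-(triethylsilyloxy)-5αH-dauc-7-en-6-one | O=C1C=C(C)[C@@H]3O[C@@H]3[C@@]2(C)[C@@H](O[Si](CC)(CC)CC)C[C@](O)(C(C)C)[C@@H]12 | intermediate
18 | 4β,10α-dihydroxy-2β-(triethylsilyloxy)-5αH-dauc-8-en-6-one | O=C1CC(C)=C[C@H](O)[C@@]2(C)[C@@H](O[Si](CC)(CC)CC)C[C@](O)(C(C)C)[C@@H]12 | intermediate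
19 | 2β-(triethylsilyloxy)-5αH-dauc-8-ene-4β,6α,10α-triol | O[C@@H]1CC(C)=C[C@H](O)[C@@]2(C)[C@@H](O[Si](CC)(CC)CC)C[C@](O)(C(C)C)[C@@H]12 | intermediate
20 | 8α,9α-epoxy-2β-(triethylsilyloxy)-5αH-daucane-4β,6α,10α-triol | O[C@@H]1C[C@]2(C)O[C@@H]2[C@H](O)[C@@]2(C)[C@@H](O[Si](CC)(CC)CC)C[C@](O)(C(C)C)[C@@H]12 | intermediate
21 | angelic acid | C/C=C(/C)C(=O)O | starting material
22 | angelic 2,4,6-trichlorobenzoic anhydride | C/C=C(/C)C(=O)OC(=O)c1c(Cl)cc(Cl)cc1Cl | intermediate
23 | 6α,10α-bis(angeloyloxy)-8α,9α-epoxy-2β-(triethylsilyloxy)-5αH-daucan-4β-ol | C/C=C(/C)C(=O)O[C@@H]1C[C@]2(C)O[C@@H]2[C@H](OC(=O)/C(C)=C\C)[C@@]2(C)[C@@H](O[Si](CC)(CC)CC)C[C@](O)(C(C)C)[C@@H]12 | intermediate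
24 | 6α,10α-bis(angeloyloxy)-8α,9α-epoxy-5αH-daucane-2β,4β-diol (CNP0265715.2) | C/C=C(/C)C(=O)O[C@@H]1C[C@]2(C)O[C@@H]2[C@H](OC(=O)/C(C)=C\C)[C@@]2(C)[C@@H](O)C[C@](O)(C(C)C)[C@@H]12 | target

Total step count: 16. Longest linear sequence: 15 steps (steps 1, 2 and 4–16; step 3 is a one-step side branch).

**Steps most likely to fail**

Step 8. The peracid may attack the C9=C10 bond competitively or oxidise twice, because all three alkenes of 12 are deactivated by the same carbonyl group.
- The fallback sets out from 12 and takes the carbonyl out of conjugation first.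
- Luche reduction (NaBH4, CeCl3·7H2O, MeOH, −78 °C), with hydride anti to the axial C1 methyl, gives dauca-4,7,9-triene-2β,6α-diol F1.
- In F1 the C4=C5 bond is an isolated tetrasubstituted alkene. Dimethyldioxirane in acetone at −20 °C should epoxidise it from the β face to give 4β,5β-epoxydauca-7,9-diene-2β,6α-diol F2.
- MnO2 in CH2Cl2 oxidises only the dienylic 6-OH, and the route is rejoined at 13.

Step 9. Retro-aldol cleavage or dehydration of the tertiary aldol may compete with epimerisation at C5 during the base treatment.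
- The fallback sets out from crude 14 and blocks the aldol oxygen before the equilibration.
- Et3SiCl/imidazole gives 4β-hydroxy-2β-(triethylsilyloxy)-5βH-dauca-7,9-dien-6-one F3.
- Me3SiOTf/2,6-lutidine caps the tertiary alcohol to give 2β-(triethylsilyloxy)-4β-(trimethylsilyloxy)-5βH-dauca-7,9-dien-6-one F4.
- DBU in warm toluene equilibrates C5, driven by the isopropyl/C6 clash alone, to 2β-(triethylsilyloxy)-4β-(trimethylsilyloxy)-5αH-dauca-7,9-dien-6-one F5.
- Citric acid in MeOH removes only the tertiary trimethylsilyl group, and the route is rejoined at 16.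

Step 6. Facial selectivity at C2 may be poor, because the C1 methyl group on the α face and the isopropyl group and C10 on the β face oppose each other.
- The fallback sets out from 10 and replaces substrate control by catalyst control.
- It uses a Corey–Bakshi–Shibata reduction with (R)-2-methyl-CBS-oxazaborolidine and catecholborane in toluene at −78 °C.
- This reduction differentiates the quaternary C1 from the C3 methylene and should give the (S)-carbinol, so the route is rejoined at 11.
- This fallback makes no compound outside the list (F0).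

**Further compounds**
F1 | step 8 | dauca-4,7,9-triene-2β,6α-diol | O[C@@H]1C=C(C)C=C[C@@]2(C)[C@@H](O)CC(C(C)C)=C12
F2 | step 8 | 4β,5β-epoxydauca-7,9-diene-2β,6α-diol | O[C@@H]1C=C(C)C=C[C@@]2(C)[C@@H](O)C[C@@]3(C(C)C)O[C@@]123
F3 | step 9 | 4β-hydroxy-2β-(triethylsilyloxy)-5βH-dauca-7,9-dien-6-one | O=C1C=C(C)C=C[C@@]2(C)[C@@H](O[Si](CC)(CC)CC)C[C@](O)(C(C)C)[C@H]12
F4 | step 9 | 2β-(triethylsilyloxy)-4β-(trimethylsilyloxy)-5βH-dauca-7,9-dien-6-one | O=C1C=C(C)C=C[C@@]2(C)[C@@H](O[Si](CC)(CC)CC)C[C@](O[Si](C)(C)C)(C(C)C)[C@H]12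
F5 | step 9 | 2β-(triethylsilyloxy)-4β-(trimethylsilyloxy)-5αH-dauca-7,9-dien-6-one | O=C1C=C(C)C=C[C@@]2(C)[C@@H](O[Si](CC)(CC)CC)C[C@](O[Si](C)(C)C)(C(C)C)[C@@H]12
F0 | step 6 | none | none
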